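**Retrosynthetic overview**

1. Feature: in the γ‑lactone ring C3 and C4 are neighbours, and the exocyclic CH2 of the 3‑hydroxy‑4‑methoxybenzyl group on C4 is benzylic. C3, C4 and that CH2 are therefore tied into a cyclopropane, whose C3–CH2 bond (benzylic and α to the lactone C=O) is cut again with hydrogen.
2. Target ⇐ equilibration at C3 to trans ⇐ hydrogenolysis of the C1–C6 cyclopropane bond and both O‑benzyl groups of a 1‑benzyl‑6‑endo‑aryl‑3‑oxabicyclo[3.1.0]hexan‑2‑one.
3. Bicycle ⇐ (Z)‑3‑arylallyl 2‑diazo‑3‑arylpropanoate: one rhodium‑carbene (2+1) addition closes the lactone and the cyclopropane together (the only ring‑forming step) and sets C4.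
4. Diazo ester ⇐ deacylative diazo transfer ⇐ C‑benzylation of the acetoacetate of the Z‑allylic alcohol with O‑benzylvanillyl bromide; Z‑allylic alcohol ⇐ Still–Gennari olefination/DIBAL from O‑benzylisovanillin.

Key step: step 7

Assumption 1: the benzyl‑protected building blocks 1 and 8 are bought as such; each is otherwise one routine step from isovanillin or vanillin.
Assumption 2: the 4R ligand series of the dirhodium carboxamidate is taken to give the (1S,5R,6R) bicycle, by analogy with the facial sense of simple allyl diazoacetates. If a pilot run shows the opposite sense, the 4S catalyst is used and nothing else changes; the same applies to the catalyst named in the fallback.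

**Route**

Step 1
Reactants: 1 3‑benzyloxy‑4‑methoxybenzaldehyde; 2 methyl 2‑[bis(2,2,2‑trifluoroethoxy)phosphoryl]acetate
Product: 3 methyl (2Z)‑3‑(3‑benzyloxy‑4‑methoxyphenyl)prop‑2‑enoate
Conditions: KHMDS, 18‑crown‑6, THF, −78 °C; light excluded
Reagents that add atoms: none
Why: Still–Gennari variant of the Horner–Wadsworth–Emmons olefination, in which the electron‑poor phosphonate with a dissociated potassium counter‑ion eliminates quickly from the kinetic adduct and should give the Z‑cinnamate predominantly, the aryl benzyl ether being inert.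

Step 2
Reactants: 3 methyl (2Z)‑3‑(3‑benzyloxy‑4‑methoxyphenyl)prop‑2‑enoate
Product: 4 (2Z)‑3‑(3‑benzyloxy‑4‑methoxyphenyl)prop‑2‑en‑1‑ol
Conditions: DIBAL‑H (2.2 equiv), CH2Cl2, −78 °C; Rochelle salt work‑up
Reagents that add atoms: none
Why: DIBAL reduction of a conjugated ester by 1,2‑hydride delivery stops at the allylic alcohol and should leave the Z double bond and the benzyl ether untouched.

Step 3
Reactants: 4 (2Z)‑3‑(3‑benzyloxy‑4‑methoxyphenyl)prop‑2‑en‑1‑ol; 5 2,2,6‑trimethyl‑4H‑1,3‑dioxin‑4‑one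
Product: 7 (2Z)‑3‑(3‑benzyloxy‑4‑methoxyphenyl)prop‑2‑en‑1‑yl 3‑oxobutanoate, via acetylketene 6 (not isolated)
Conditions: toluene, reflux, acetone distilled off
Reagents that add atoms: none
Why: Acetoacetylation by retro‑hetero‑Diels–Alder release of acetylketene and its capture by the primary alcohol, under neutral conditions that should not disturb the Z geometry.

Step 4
Reactants: 8 (4‑benzyloxy‑3‑methoxyphenyl)methanol
Product: 9 4‑benzyloxy‑3‑methoxybenzyl bromide
Conditions: PBr3 (0.4 equiv), Et2O, 0 °C; used crude at once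
Reagents that add atoms: phosphorus tribromide, BrP(Br)Br
Why: Bromination of an electron‑rich benzylic alcohol with PBr3 through the phosphite ester and bromide displacement; the labile bromide is not stored.

Step 5
Reactants: 7 (2Z)‑3‑(3‑benzyloxy‑4‑methoxyphenyl)prop‑2‑en‑1‑yl 3‑oxobutanoate; 9 4‑benzyloxy‑3‑methoxybenzyl bromide
Product: 10 (2Z)‑3‑(3‑benzyloxy‑4‑methoxyphenyl)prop‑2‑en‑1‑yl 2‑(4‑benzyloxy‑3‑methoxybenzyl)‑3‑oxobutanoate (racemic at C2)
Conditions: K2CO3, acetone, rt to 40 °C; 7 in slight excess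
Reagents that add atoms: none
Why: Acetoacetic ester alkylation, the doubly stabilised enolate being C‑alkylated by the reactive benzylic bromide (SN2) while the excess of 7 limits dialkylation; the new stereocentre is uncontrolled and is destroyed in step 6.

Step 6
Reactants: 10 (2Z)‑3‑(3‑benzyloxy‑4‑methoxyphenyl)prop‑2‑en‑1‑yl 2‑(4‑benzyloxy‑3‑methoxybenzyl)‑3‑oxobutanoate
Product: 11 (2Z)‑3‑(3‑benzyloxy‑4‑methoxyphenyl)prop‑2‑en‑1‑yl 3‑(4‑benzyloxy‑3‑methoxyphenyl)‑2‑diazopropanoate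
Conditions: p‑ABSA (1.3 equiv), DBU (1.5 equiv), MeCN, 0 °C to rt; kept cold and used promptly
Reagents that add atoms: 4‑acetamidobenzenesulfonyl azide (p‑ABSA), CC(=O)Nc1ccc(cc1)S(=O)(=O)N=[N+]=[N-]
Why: Regitz deacylative diazo transfer, in which the enolate adds to the terminal nitrogen of the sulfonyl azide and the adduct fragments with transfer of the acetyl group to the sulfonamide nitrogen, leaving the α‑diazo ester.

Step 7
Reactants: 11 (2Z)‑3‑(3‑benzyloxy‑4‑methoxyphenyl)prop‑2‑en‑1‑yl 3‑(4‑benzyloxy‑3‑methoxyphenyl)‑2‑diazopropanoate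
Product: 12 (1S,5R,6R)‑1‑(4‑benzyloxy‑3‑methoxybenzyl)‑6‑(3‑benzyloxy‑4‑methoxyphenyl)‑3‑oxabicyclo[3.1.0]hexan‑2‑one (aryl endo)
Conditions: Rh2(4R‑MACIM)4 (2 mol%), CH2Cl2, reflux, 11 added over about 10 h by syringe pump
Reagents that add atoms: none
Why: Loss of nitrogen at the dirhodium centre gives an electrophilic rhodium carbene at the future C3, which adds in a concerted, asynchronous (2+1) manner to the tethered electron‑rich Z‑styrenyl alkene and so forms the C3–C4 bond and the temporary C3–benzylic bond. The closest known reaction type is the enantioselective intramolecular cyclopropanation of allylic α‑alkyl diazoacetates with chiral dirhodium(II) carboxamidates. The γ‑lactone closes in a 5‑exo sense (carbene carbon onto the proximal alkene carbon through the O–CH2 tether, only the cis‑fused bicycle being possible), and the cyclopropane closes by the cheletropic addition across both alkene carbons. C5 (the later C4) is set by the catalyst's choice of alkene face, C1 follows from the enforced cis fusion, and C6 follows from the stereospecific syn addition, which places the aryl group of the Z‑alkene endo. The step needs alkene addition to win over the 1,2‑hydride shift from the benzylic CH2 beside the carbene carbon; the three‑atom tether holding a nucleophilic alkoxystyrene at the carbene, the electron‑rich carboxamidate ligands and slow addition should secure this. It also needs face selectivity, which the Z geometry secures because cis‑disubstituted allyl esters fit the carboxamidate pocket best.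

Step 8
Reactants: 12 (1S,5R,6R)‑1‑(4‑benzyloxy‑3‑methoxybenzyl)‑6‑(3‑benzyloxy‑4‑methoxyphenyl)‑3‑oxabicyclo[3.1.0]hexan‑2‑one
Product: 13 (4R)‑3‑(4‑hydroxy‑3‑methoxybenzyl)‑4‑(3‑hydroxy‑4‑methoxybenzyl)dihydrofuran‑2(3H)‑one (C3 epimer mixture)
Conditions: H2 (1–3 atm), 10% Pd/C, EtOAc–EtOH, rt
Reagents that add atoms: none
Why: Heterogeneous hydrogenolysis should cleave the C1–C6 bond, the one cyclopropane bond that is both benzylic (p‑methoxyphenyl donor) and α to the lactone carbonyl, and remove both aryl benzyl ethers in the same operation; C5 is untouched and becomes (R)‑C4, C6 becomes a CH2 and C3 may emerge as either epimer.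

Step 9
Reactants: 13 (4R)‑3‑(4‑hydroxy‑3‑methoxybenzyl)‑4‑(3‑hydroxy‑4‑methoxybenzyl)dihydrofuran‑2(3H)‑one (C3 epimer mixture)
Product: 14 (3R,4R)‑3‑(4‑hydroxy‑3‑methoxybenzyl)‑4‑(3‑hydroxy‑4‑methoxybenzyl)dihydrofuran‑2(3H)‑one
Conditions: NaOMe (5 equiv), MeOH, rt to 50 °C; then 1 M HCl to pH 2
Reagents that add atoms: none
Why: Base‑mediated epimerisation through the lactone enolate should drive C3 to the thermodynamically preferred trans‑3,4‑disubstituted lactone while C4, which has no acidic hydrogen, is untouched; the acidic work‑up reprotonates the phenoxides and recloses any methanolysed lactone.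

**Compound list**

1 | 3‑benzyloxy‑4‑methoxybenzaldehyde (O‑benzylisovanillin) | COc1ccc(C=O)cc1OCc1ccccc1 | starting material
2 | methyl 2‑[bis(2,2,2‑trifluoroethoxy)phosphoryl]acetate | COC(=O)CP(=O)(OCC(F)(F)F)OCC(F)(F)F | starting material
3 | methyl (2Z)‑3‑(3‑benzyloxy‑4‑methoxyphenyl)prop‑2‑enoate | COC(=O)/C=C\c1ccc(OC)c(OCc2ccccc2)c1 | intermediate
4 | (2Z)‑3‑(3‑benzyloxy‑4‑methoxyphenyl)prop‑2‑en‑1‑ol | OC/C=C\c1ccc(OC)c(OCc2ccccc2)c1 | intermediate
5 | 2,2,6‑trimethyl‑4H‑1,3‑dioxin‑4‑one | CC1=CC(=O)OC(C)(C)O1 | starting material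
6 | acetylketene | CC(=O)C=C=O | intermediate (not isolated)
7 | (2Z)‑3‑(3‑benzyloxy‑4‑methoxyphenyl)prop‑2‑en‑1‑yl 3‑oxobutanoate | CC(=O)CC(=O)OC/C=C\c1ccc(OC)c(OCc2ccccc2)c1 | intermediate
8 | (4‑benzyloxy‑3‑methoxyphenyl)methanol | COc1cc(CO)ccc1OCc1ccccc1 | starting material
9 | 4‑benzyloxy‑3‑methoxybenzyl bromide | COc1cc(CBr)ccc1OCc1ccccc1 | intermediate
10 | (2Z)‑3‑(3‑benzyloxy‑4‑methoxyphenyl)prop‑2‑en‑1‑yl 2‑(4‑benzyloxy‑3‑methoxybenzyl)‑3‑oxobutanoate | CC(=O)C(Cc1ccc(OCc2ccccc2)c(OC)c1)C(=O)OC/C=C\c1ccc(OC)c(OCc2ccccc2)c1 | intermediate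
11 | (2Z)‑3‑(3‑benzyloxy‑4‑methoxyphenyl)prop‑2‑en‑1‑yl 3‑(4‑benzyloxy‑3‑methoxyphenyl)‑2‑diazopropanoate | [N-]=[N+]=C(Cc1ccc(OCc2ccccc2)c(OC)c1)C(=O)OC/C=C\c1ccc(OC)c(OCc2ccccc2)c1 | intermediate
12 | (1S,5R,6R)‑1‑(4‑benzyloxy‑3‑methoxybenzyl)‑6‑(3‑benzyloxy‑4‑methoxyphenyl)‑3‑oxabicyclo[3.1.0]hexan‑2‑one | O=C1OC[C@@H]2[C@H](c3ccc(OC)c(OCc4ccccc4)c3)[C@]12Cc1ccc(OCc2ccccc2)c(OC)c1 | intermediate
13 | (4R)‑3‑(4‑hydroxy‑3‑methoxybenzyl)‑4‑(3‑hydroxy‑4‑methoxybenzyl)dihydrofuran‑2(3H)‑one, C3 epimer mixture | COc1ccc(C[C@H]2COC(=O)C2Cc2ccc(O)c(OC)c2)cc1O | intermediate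
14 | (3R,4R)‑3‑(4‑hydroxy‑3‑methoxybenzyl)‑4‑(3‑hydroxy‑4‑methoxybenzyl)dihydrofuran‑2(3H)‑one | COc1ccc(C[C@H]2COC(=O)[C@@H]2Cc2ccc(O)c(OC)c2)cc1O | target

Total step count: 9
Longest linear sequence: 8 steps (1, 2, 3, 5, 6, 7, 8, 9); step 4 is a one‑step side branch.

**Steps most likely to fail**

Step 7. The 1,2‑hydride shift from the benzylic CH2 beside the carbene carbon may outrun alkene addition, or the α‑substituent may erode the face selection. The fallback sets out from 7 and comes back at 14; it takes the C3 arm off the carbene and installs it later by enolate alkylation. Diazo transfer to 7 (p‑ABSA, Et3N, MeCN) should give (2Z)‑3‑(3‑benzyloxy‑4‑methoxyphenyl)prop‑2‑en‑1‑yl 2‑diazo‑3‑oxobutanoate F1, which aqueous LiOH deacetylates in the same flask to (2Z)‑3‑(3‑benzyloxy‑4‑methoxyphenyl)prop‑2‑en‑1‑yl diazoacetate F2. Rh2(5R‑MEPY)4 in refluxing CH2Cl2 (a carbene without β‑hydrogen, the best‑documented substrate class for this catalyst family) should give (1S,5R,6S)‑6‑(3‑benzyloxy‑4‑methoxyphenyl)‑3‑oxabicyclo[3.1.0]hexan‑2‑one F3. H2 over Pd/C should cleave C1–C6 and the benzyl ether to (4R)‑4‑(3‑hydroxy‑4‑methoxybenzyl)dihydrofuran‑2(3H)‑one F4, and BnBr/K2CO3 in acetone re‑protects the phenol as (4R)‑4‑(3‑benzyloxy‑4‑methoxybenzyl)dihydrofuran‑2(3H)‑one F5. LiHMDS in THF at −78 °C followed by bromide 9 should alkylate the enolate anti to the C4 substituent and give (3R,4R)‑3‑(4‑benzyloxy‑3‑methoxybenzyl)‑4‑(3‑benzyloxy‑4‑methoxybenzyl)dihydrofuran‑2(3H)‑one F6. H2 over Pd/C then removes both benzyl groups and gives 14 directly, without the equilibration step.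

Step 8. Hydrogen may be taken up at the other benzylic cyclopropane bond (C5–C6), or cleavage at the quaternary C1 may stall after the benzyl ethers have gone. The fallback sets out from 12 and comes back at 13; it replaces surface hydrogenolysis by an ionic ring opening. Et3SiH with TFA in CH2Cl2 at 0 °C should protonate the lactone carbonyl, open the C1–C6 bond toward the p‑methoxybenzylic cation and deliver hydride to it. This gives (4R)‑3‑(4‑benzyloxy‑3‑methoxybenzyl)‑4‑(3‑benzyloxy‑4‑methoxybenzyl)dihydrofuran‑2(3H)‑one as its C3 epimer mixture F7. Plain debenzylation with H2 over Pd/C then gives 13.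

Step 1. Z selectivity may be incomplete, or the Z‑cinnamate may isomerise in light, which would lower the face selectivity of step 7. The fallback sets out from 1 and comes back at 4; it fixes the geometry by syn semi‑hydrogenation instead of kinetic olefination. Ohira–Bestmann homologation of 1 (dimethyl (1‑diazo‑2‑oxopropyl)phosphonate, K2CO3, MeOH) should give 2‑benzyloxy‑4‑ethynyl‑1‑methoxybenzene F8. n‑BuLi in THF at −78 °C followed by paraformaldehyde gives 3‑(3‑benzyloxy‑4‑methoxyphenyl)prop‑2‑yn‑1‑ol F9. H2 over Lindlar catalyst with quinoline in EtOAc then gives 4, the benzyl ether surviving.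

**Further compounds**

F1 | step 7 | (2Z)‑3‑(3‑benzyloxy‑4‑methoxyphenyl)prop‑2‑en‑1‑yl 2‑diazo‑3‑oxobutanoate | CC(=O)C(=[N+]=[N-])C(=O)OC/C=C\c1ccc(OC)c(OCc2ccccc2)c1
F2 | step 7 | (2Z)‑3‑(3‑benzyloxy‑4‑methoxyphenyl)prop‑2‑en‑1‑yl diazoacetate | [N-]=[N+]=CC(=O)OC/C=C\c1ccc(OC)c(OCc2ccccc2)c1
F3 | step 7 | (1S,5R,6S)‑6‑(3‑benzyloxy‑4‑methoxyphenyl)‑3‑oxabicyclo[3.1.0]hexan‑2‑one | O=C1OC[C@@H]2[C@H](c3ccc(OC)c(OCc4ccccc4)c3)[C@H]12
F4 | step 7 | (4R)‑4‑(3‑hydroxy‑4‑methoxybenzyl)dihydrofuran‑2(3H)‑one | COc1ccc(C[C@H]2COC(=O)C2)cc1O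
F5 | step 7 | (4R)‑4‑(3‑benzyloxy‑4‑methoxybenzyl)dihydrofuran‑2(3H)‑one | COc1ccc(C[C@H]2COC(=O)C2)cc1OCc1ccccc1
F6 | step 7 | (3R,4R)‑3‑(4‑benzyloxy‑3‑methoxybenzyl)‑4‑(3‑benzyloxy‑4‑methoxybenzyl)dihydrofuran‑2(3H)‑one | COc1ccc(C[C@H]2COC(=O)[C@@H]2Cc2ccc(OCc3ccccc3)c(OC)c2)cc1OCc1ccccc1
F7 | step 8 | (4R)‑3‑(4‑benzyloxy‑3‑methoxybenzyl)‑4‑(3‑benzyloxy‑4‑methoxybenzyl)dihydrofuran‑2(3H)‑one, C3 epimer mixture | COc1ccc(C[C@H]2COC(=O)C2Cc2ccc(OCc3ccccc3)c(OC)c2)cc1OCc1ccccc1
F8 | step 1 | 2‑benzyloxy‑4‑ethynyl‑1‑methoxybenzene | C#Cc1ccc(OC)c(OCc2ccccc2)c1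
F9 | step 1 | 3‑(3‑benzyloxy‑4‑methoxyphenyl)prop‑2‑yn‑1‑ol | OCC#Cc1ccc(OC)c(OCc2ccccc2)c1
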